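**Plan**

- Retrosynthesis first cuts the two ester C–O bonds (methacrylate on O8, acetate on O11) and the two C11–CH3 bonds, leading back to a C11 methyl ester on C7.
- Enabling feature (guaiane numbering, defined below): the run C7(C11)–C8(O)–C9–C10(C14)–C1 is an ester α-carbon, an aldol carbinol and a crotonaldehyde unit strung between the two α-carbons of a cyclopentanone whose carbonyl carbon is C11. Cutting C1–C10 and C7–C8 and re-joining C1–C11 therefore contracts the seven-membered ring to ring C1–C5–C6–C7–C11 of a diquinane enedione.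
- The diquinane is cut by a Pauson–Khand disconnection to a 1,6-enyne, made from 5-bromopent-2-yne and acrolein.
- Forward: chain assembly, both five-membered rings in one carbonylative cyclisation, oxidation to the enedione, three-carbon ring expansion to the seven-membered ring, then the functional-group endgame.
- Stereochemistry: C10 from the amine catalyst; C8 from the chair of the bridged ketol; C1 by thermodynamic γ-protonation; C7 by kinetic protonation of an ester enolate on the face away from the 8-silyloxy group.

Key step: step 6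

Numbering used from compound 10 onward: C1 ring-fusion CH, C2 CH2, C3 carbonyl (or carbinol), C4=C5 alkene with methyl C15 on C4, C6 CH2, C7 CH bearing C11, C8 CH–O, C9 CH2, C10 CH bearing methyl C14.

Assumption: compounds 4 to 8 are racemic (6 and 7 as diastereomer mixtures) and the C3 carbinol of 13 to 19 is carried as an epimer mixture, because these centres are erased later (by enolisation in step 6 and by oxidation in step 12).

**Route**

Step 1
Reactants: 1 5-bromopent-2-yne; 2 acrolein
Product: 4 oct-1-en-6-yn-3-ol (racemic), via pent-3-ynylmagnesium bromide 3 (not isolated)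
Conditions: Mg, THF, 25 → 50 °C; then 2, −78 °C; aq. NH4Cl
Reagents that add atoms: none
Why: Grignard formation from the primary homopropargylic bromide and 1,2-addition to acrolein at low temperature should give the allylic alcohol; the new carbinol centre is racemic and is oxidised later.

Step 2
Reactants: 4 oct-1-en-6-yn-3-ol
Product: 5 tert-butyldimethyl(oct-1-en-6-yn-3-yloxy)silane
Conditions: tBuMe2SiCl, imidazole, DMF, 25 °C
Reagents that add atoms: tert-butyldimethylsilyl chloride, CC(C)(C)[Si](C)(C)Cl
Why: Standard silyl ether formation masks the allylic alcohol, which could otherwise isomerise to the ketone under the rhodium carbonylation of step 3.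

Step 3
Reactants: 5 tert-butyldimethyl(oct-1-en-6-yn-3-yloxy)silane
Product: 6 6-(tert-butyldimethylsilyloxy)-2-methylbicyclo[3.3.0]oct-1-en-3-one (racemic diastereomer mixture)
Conditions: [RhCl(CO)2]2 (5 mol %), CO (1 atm), Bu2O, 130 °C
Reagents that add atoms: carbon monoxide, [C-]#[O+]
Why: The intramolecular Pauson–Khand reaction of a 1,6-enyne joins alkene, alkyne and CO into the bicyclo[3.3.0]oct-1-en-3-one with the alkyne methyl α to the new carbonyl; the ring-fusion centre should form mainly anti to the silyloxy group, and both diastereomers converge on 8.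

Step 4
Reactants: 6 6-(tert-butyldimethylsilyloxy)-2-methylbicyclo[3.3.0]oct-1-en-3-one
Product: 7 6-hydroxy-2-methylbicyclo[3.3.0]oct-1-en-3-one
Conditions: HF (48% aq.), MeCN, 0 → 25 °C
Reagents that add atoms: none
Why: Acidic fluoride desilylation frees the secondary alcohol without touching the enone and avoids base-induced vinylogous elimination.

Step 5
Reactants: 7 6-hydroxy-2-methylbicyclo[3.3.0]oct-1-en-3-one
Product: 8 2-methylbicyclo[3.3.0]oct-1-ene-3,6-dione (racemic)
Conditions: Dess–Martin periodinane, CH2Cl2, 0 → 25 °C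
Reagents that add atoms: none
Why: Dess–Martin oxidation of a secondary alcohol under nearly neutral conditions should give the enedione; its ring-fusion CH is α to one ketone and γ to the enone and therefore labile, so 8 is used as the racemate.

Step 6
Reactants: 8 2-methylbicyclo[3.3.0]oct-1-ene-3,6-dione; 9 (E)-crotonaldehyde
Product: 12 methyl (1R,7R,8R,10S)-8-hydroxy-3-oxo-12,13-dinorguai-4-en-11-oate, via aldehyde 10 (not isolated), via bridged ketol 11 (not isolated)
Conditions: 9 (1.5 equiv), (R)-α,α-diphenylprolinol trimethylsilyl ether (20 mol %), PhCO2H (20 mol %), toluene, 0 °C, argon; evaporate excess 9; then K2CO3 (0.5 equiv), MeOH, 0 → 25 °C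
Reagents that add atoms: methanol, CO
Why: Proposed new method: the amine turns 9 into an iminium ion whose Si face at C3 (the future C10) is open, and the C1 carbanion of 8, the one carbon that is α to the C11 ketone and γ to the C3 enone at once, adds there to give 10; carbonate in methanol then enolises C7, which closes on the C8 aldehyde in a reversible 6-(enolexo)-exo-trig aldol to the bicyclo[3.2.1]octan-8-one 11, and methoxide adds to its strained, non-conjugated bridge ketone C11 and expels C1 as the extended enolate of the enone, so that ring C1–C5–C6–C7–C11 grows into the seven-membered ring by C–C cleavage and not by direct closure. The closest known reaction type is the Michael–aldol–retro-Dieckmann ring expansion of 2-acyl- and 2-alkoxycarbonylcyclopentanones with enals, which has also been run with a prolinol-ether-catalysed Michael step; new here is the vinylogous ketone as activating and leaving group. C10 is fixed by the catalyst, C8 by the chair of 11 in which methyl and hydroxyl are both equatorial (O8 cis to C14), C1 by thermodynamic γ-protonation of the dienolate (C2 trans to C14), and C7 by equilibration of the ester α-carbon to the trans hydroxy ester, the epimer that step 9 inverts. The step needs attack through C1 and not through C4 or oxygen (only C1 is stabilised by both carbonyls), cleavage of C1–C11 and not of C7–C11 (only C1 leaves as a stabilised anion, and the conjugated C3 ketone is the poorer electrophile), and the C1/C10 relative topicity that places the methyl equatorial in 11, for which the substrate offers only the difference between its CH2 and C=O flanks.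

Step 7
Reactants: 12 methyl (1R,7R,8R,10S)-8-hydroxy-3-oxo-12,13-dinorguai-4-en-11-oate
Product: 13 methyl (1R,7R,8R,10S)-3,8-dihydroxy-12,13-dinorguai-4-en-11-oate (C3 epimers)
Conditions: NaBH4, CeCl3·7H2O, MeOH, −40 → 0 °C
Reagents that add atoms: none
Why: Luche reduction delivers hydride 1,2 to the enone only (the ester is untouched), which masks C3 against bases and organometallics and freezes the C1 configuration; the C3 carbinol forms as an inconsequential epimer mixture.

Step 8
Reactants: 13 methyl (1R,7R,8R,10S)-3,8-dihydroxy-12,13-dinorguai-4-en-11-oate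
Product: 14 methyl (1R,7R,8R,10S)-3,8-bis(tert-butyldimethylsilyloxy)-12,13-dinorguai-4-en-11-oate
Conditions: tBuMe2SiOTf, 2,6-lutidine, CH2Cl2, −78 → 0 °C
Reagents that add atoms: tert-butyldimethylsilyl trifluoromethanesulfonate, CC(C)(C)[Si](C)(C)OS(=O)(=O)C(F)(F)F
Why: Silyl triflate/lutidine silylation of both secondary alcohols protects O3 and places on O8 the bulky group that steers step 9.

Step 9
Reactants: 14 methyl (1R,7R,8R,10S)-3,8-bis(tert-butyldimethylsilyloxy)-12,13-dinorguai-4-en-11-oate
Product: 16 methyl (1R,7S,8R,10S)-3,8-bis(tert-butyldimethylsilyloxy)-12,13-dinorguai-4-en-11-oate, via lithium enolate 15 (not isolated)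
Conditions: LiN(iPr)2, THF, −78 °C; then tBuCO2H in THF, −78 °C
Reagents that add atoms: none
Why: Deprotonation and kinetic protonation of an ester enolate: in 15 allylic 1,3-strain with the enolate oxygens should turn the C8–OSi bond out of the enolate plane so that the silyloxy group covers one face of C7, and the bulky acid then delivers the proton to the other face, giving H7 trans to O8 and hence the contra-thermodynamic 7S ester cis to the silyloxy group.

Step 10
Reactants: 16 methyl (1R,7S,8R,10S)-3,8-bis(tert-butyldimethylsilyloxy)-12,13-dinorguai-4-en-11-oate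
Product: 18 (1R,7S,8R,10S)-3,8-bis(tert-butyldimethylsilyloxy)guai-4-en-11-ol, via methyl ketone 17 (not isolated)
Conditions: MeLi, CeCl3 (anhydrous), THF, −78 → 0 °C; aq. NH4Cl
Reagents that add atoms: methyllithium, C[Li]
Why: Organocerium double addition to the ester through methyl ketone 17 builds the C11 carbinol with its two methyl groups; the low basicity of the cerium reagent should keep C7 of 16 and 17 from enolising, so its configuration is kept.

Step 11
Reactants: 18 (1R,7S,8R,10S)-3,8-bis(tert-butyldimethylsilyloxy)guai-4-en-11-ol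
Product: 19 (1R,7S,8R,10S)-guai-4-ene-3,8,11-triol (C3 epimers)
Conditions: Bu4NF, THF, 25 → 45 °C
Reagents that add atoms: none
Why: Fluoride desilylation under basic conditions removes both silyl ethers without ionising the acid-sensitive cyclopentenyl carbinol.

Step 12
Reactants: 19 (1R,7S,8R,10S)-guai-4-ene-3,8,11-triol
Product: 20 (1R,7S,8R,10S)-8,11-dihydroxyguai-4-en-3-one
Conditions: MnO2 (activated, excess), CH2Cl2, 25 °C
Reagents that add atoms: none
Why: MnO2 oxidises only the allylic C3 alcohol, leaving the saturated secondary and the tertiary alcohol, and so restores the enone; both C3 epimers give the same ketone.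

Step 13
Reactants: 20 (1R,7S,8R,10S)-8,11-dihydroxyguai-4-en-3-one; 21 methacrylic anhydride
Product: 22 (1R,7S,8R,10S)-11-hydroxy-3-oxoguai-4-en-8-yl 2-methylprop-2-enoate
Conditions: Et3N, 4-(dimethylamino)pyridine (cat.), CH2Cl2, 0 → 25 °C
Reagents that add atoms: none
Why: Nucleophile-catalysed acyl transfer from the anhydride should esterify the secondary C8 alcohol selectively, because the tertiary C11 alcohol does not react under these mild conditions.

Step 14
Reactants: 22 (1R,7S,8R,10S)-11-hydroxy-3-oxoguai-4-en-8-yl 2-methylprop-2-enoate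
Product: 23 (1R,7S,8R,10S)-11-acetoxy-3-oxoguai-4-en-8-yl 2-methylprop-2-enoate (CNP0318307.1)
Conditions: Ac2O, Me3SiOTf (5 mol %), CH2Cl2, −20 → 0 °C
Reagents that add atoms: acetic anhydride, CC(=O)OC(C)=O
Why: Silyl-triflate-catalysed acetylation with acetic anhydride is a known way to esterify hindered tertiary alcohols quickly at low temperature, which should outpace ionisation at C11 and leave enone and methacrylate untouched.

**Compound list**

1 | 5-bromopent-2-yne | CC#CCCBr | starting material
2 | acrolein | C=CC=O | starting material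
3 | pent-3-ynylmagnesium bromide | CC#CCC[Mg]Br | intermediate
4 | oct-1-en-6-yn-3-ol (racemic) | C=CC(O)CCC#CC | intermediate
5 | tert-butyldimethyl(oct-1-en-6-yn-3-yloxy)silane (racemic) | C=CC(O[Si](C)(C)C(C)(C)C)CCC#CC | intermediate
6 | 6-(tert-butyldimethylsilyloxy)-2-methylbicyclo[3.3.0]oct-1-en-3-one (racemic, diastereomer mixture) | CC1=C2CCC(O[Si](C)(C)C(C)(C)C)C2CC1=O | intermediate
7 | 6-hydroxy-2-methylbicyclo[3.3.0]oct-1-en-3-one (racemic, diastereomer mixture) | CC1=C2CCC(O)C2CC1=O | intermediate
8 | 2-methylbicyclo[3.3.0]oct-1-ene-3,6-dione (racemic) | CC1=C2CCC(=O)C2CC1=O | intermediate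
9 | (E)-crotonaldehyde | C/C=C/C=O | starting material
10 | (3S)-3-[(5R)-2-methyl-3,6-dioxobicyclo[3.3.0]oct-1-en-5-yl]butanal (Michael adduct, C1–C10 bond formed) | O=CC[C@H](C)[C@]12CC(=O)C(C)=C1CCC2=O | intermediate
11 | bridged ketol (1R,7R,8R,10S): C7–C8 aldol of 10, a bicyclo[3.2.1]octan-8-one with C11 as the one-carbon bridge between C1 and C7, fused to the cyclopentenone; 8-OH and 10-CH3 equatorial | O[C@@H]1C[C@H](C)[C@]23CC(=O)C(C)=C2C[C@H]1C3=O | intermediate
12 | methyl (1R,7R,8R,10S)-8-hydroxy-3-oxo-12,13-dinorguai-4-en-11-oate (ester on C7 trans to 8-OH) | O[C@@H]1C[C@H](C)[C@H]2CC(=O)C(C)=C2C[C@H]1C(=O)OC | intermediate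
13 | methyl (1R,7R,8R,10S)-3,8-dihydroxy-12,13-dinorguai-4-en-11-oate (C3 epimers) | O[C@@H]1C[C@H](C)[C@H]2CC(O)C(C)=C2C[C@H]1C(=O)OC | intermediate
14 | methyl (1R,7R,8R,10S)-3,8-bis(tert-butyldimethylsilyloxy)-12,13-dinorguai-4-en-11-oate | CC(C)(C)[Si](C)(C)O[C@@H]1C[C@H](C)[C@H]2CC(O[Si](C)(C)C(C)(C)C)C(C)=C2C[C@H]1C(=O)OC | intermediate
15 | lithium enolate of 14 (C7=C11, enolate geometry open) | CC(C)(C)[Si](C)(C)O[C@@H]1C[C@H](C)[C@H]2CC(O[Si](C)(C)C(C)(C)C)C(C)=C2CC1=C(OC)O[Li] | intermediate
16 | methyl (1R,7S,8R,10S)-3,8-bis(tert-butyldimethylsilyloxy)-12,13-dinorguai-4-en-11-oate (ester cis to 8-OSi) | CC(C)(C)[Si](C)(C)O[C@@H]1C[C@H](C)[C@H]2CC(O[Si](C)(C)C(C)(C)C)C(C)=C2C[C@@H]1C(=O)OC | intermediate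
17 | (1R,7S,8R,10S)-3,8-bis(tert-butyldimethylsilyloxy)-13-norguai-4-en-11-one (methyl ketone) | CC(C)(C)[Si](C)(C)O[C@@H]1C[C@H](C)[C@H]2CC(O[Si](C)(C)C(C)(C)C)C(C)=C2C[C@@H]1C(C)=O | intermediate
18 | (1R,7S,8R,10S)-3,8-bis(tert-butyldimethylsilyloxy)guai-4-en-11-ol | CC(C)(C)[Si](C)(C)O[C@@H]1C[C@H](C)[C@H]2CC(O[Si](C)(C)C(C)(C)C)C(C)=C2C[C@@H]1C(C)(C)O | intermediate
19 | (1R,7S,8R,10S)-guai-4-ene-3,8,11-triol (C3 epimers) | O[C@@H]1C[C@H](C)[C@H]2CC(O)C(C)=C2C[C@@H]1C(C)(C)O | intermediate
20 | (1R,7S,8R,10S)-8,11-dihydroxyguai-4-en-3-one | O[C@@H]1C[C@H](C)[C@H]2CC(=O)C(C)=C2C[C@@H]1C(C)(C)O | intermediate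
21 | methacrylic anhydride | C=C(C)C(=O)OC(=O)C(C)=C | starting material
22 | (1R,7S,8R,10S)-11-hydroxy-3-oxoguai-4-en-8-yl 2-methylprop-2-enoate | C=C(C)C(=O)O[C@@H]1C[C@H](C)[C@H]2CC(=O)C(C)=C2C[C@@H]1C(C)(C)O | intermediate
23 | (1R,7S,8R,10S)-11-acetoxy-3-oxoguai-4-en-8-yl 2-methylprop-2-enoate | C=C(C)C(=O)O[C@@H]1C[C@H](C)[C@H]2CC(=O)C(C)=C2C[C@@H]1C(C)(C)OC(C)=O | target

**Step count and risks**

Total step count: 14. Longest linear sequence: 14 steps (1 to 23).

Steps most likely to fail:

Step 6 (new method). Three processes may undo it: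
- the methoxide cleavage of C1–C11 may not outrun retro-aldol back to 10 or dehydration of 12;
- the Michael addition may proceed through C4 or oxygen;
- the C1/C10 topicity may place the methyl axial in the ketol and so give the C8 epimer.

The fallback runs the same expansion on a true 2,2-disubstituted cyclopentane-1,3-dione, where each event is established chemistry. It sets out from crotonaldehyde 9 (commercial cyclopentane-1,3-dione and 1-bromobutan-2-one take the place of 8) and returns at 12. C-Alkylation of cyclopentane-1,3-dione with 1-bromobutan-2-one in aqueous KOH should give 2-(2-oxobutyl)cyclopentane-1,3-dione F1. The same (R)-prolinol ether catalyst adds F1 to 9 to give (3S)-3-[2,5-dioxo-1-(2-oxobutyl)cyclopentyl]butanal F2, in which C1 carries two identical acyl arms and is not a stereocentre. K2CO3 in methanol closes the bridged ketol 2-hydroxy-4-methyl-5-(2-oxobutyl)bicyclo[3.2.1]octane-6,8-dione F3, and methoxide opens its bridge ketone in a classical retro-Claisen of a non-enolisable 1,3-diketone to methyl 2-hydroxy-4-methyl-6-oxo-5-(2-oxobutyl)cycloheptane-1-carboxylate F4. Base-mediated cyclodehydration of the 1,4-diketone of F4 (C4 onto the C5 ketone) then closes the cyclopentenone and gives 12. Here the reversible aldol chooses the arm, so the equatorial-methyl ketol is reached under equilibrium and no Michael topicity is needed.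

Step 9. The proton is a small electrophile, so facial selection at C7 may be poor, and enolate 15 may lose silanolate by β-elimination on warming. The fallback replaces ionic protonation by hydrogen-atom transfer; it sets out from 14 and returns at 16. Enolate 15 (from 14 as in step 9) is trapped with PhSeBr at −78 °C to give methyl 3,8-bis(tert-butyldimethylsilyloxy)-7-(phenylselanyl)-12,13-dinorguai-4-en-11-oate F5. Bu3SnH with azobisisobutyronitrile in toluene at 80 °C then generates the C7 radical, which should take hydrogen from the bulky stannane on the face away from the 8-silyloxy group and give 16.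

Step 14. Under the Lewis acid the tertiary carbinol may ionise (elimination to the isopropenyl compound, or acyl scrambling through the neighbouring methacrylate), or acetylation may stall for steric reasons. The fallback installs the acetate on the alkoxide before the methacrylate exists; it sets out from 18 and returns at 23. Deprotonation of 18 with KN(SiMe3)2 and quench with Ac2O should give (1R,7S,8R,10S)-3,8-bis(tert-butyldimethylsilyloxy)guai-4-en-11-yl acetate F6. Pyridine-buffered HF·pyridine in THF removes both silyl groups to give (1R,7S,8R,10S)-3,8-dihydroxyguai-4-en-11-yl acetate F7. MnO2 oxidises the allylic alcohol to (1R,7S,8R,10S)-8-hydroxy-3-oxoguai-4-en-11-yl acetate F8. Acylation of F8 with 21, Et3N and 4-(dimethylamino)pyridine at low temperature then gives 23.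

Further compounds
F1 | step 6 | 2-(2-oxobutyl)cyclopentane-1,3-dione | CCC(=O)CC1C(=O)CCC1=O
F2 | step 6 | (3S)-3-[2,5-dioxo-1-(2-oxobutyl)cyclopentyl]butanal | O=CC[C@H](C)C1(CC(=O)CC)C(=O)CCC1=O
F3 | step 6 | 2-hydroxy-4-methyl-5-(2-oxobutyl)bicyclo[3.2.1]octane-6,8-dione (bridged ketol, OH and CH3 equatorial) | O[C@@H]1C[C@H](C)[C@]2(CC(=O)CC)C(=O)C[C@H]1C2=O
F4 | step 6 | methyl 2-hydroxy-4-methyl-6-oxo-5-(2-oxobutyl)cycloheptane-1-carboxylate | O[C@@H]1C[C@H](C)C(CC(=O)CC)C(=O)C[C@H]1C(=O)OC
F5 | step 9 | methyl 3,8-bis(tert-butyldimethylsilyloxy)-7-(phenylselanyl)-12,13-dinorguai-4-en-11-oate | CC(C)(C)[Si](C)(C)O[C@@H]1C[C@H](C)[C@H]2CC(O[Si](C)(C)C(C)(C)C)C(C)=C2CC1([Se]c3ccccc3)C(=O)OC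
F6 | step 14 | (1R,7S,8R,10S)-3,8-bis(tert-butyldimethylsilyloxy)guai-4-en-11-yl acetate | CC(C)(C)[Si](C)(C)O[C@@H]1C[C@H](C)[C@H]2CC(O[Si](C)(C)C(C)(C)C)C(C)=C2C[C@@H]1C(C)(C)OC(C)=O
F7 | step 14 | (1R,7S,8R,10S)-3,8-dihydroxyguai-4-en-11-yl acetate | O[C@@H]1C[C@H](C)[C@H]2CC(O)C(C)=C2C[C@@H]1C(C)(C)OC(C)=O
F8 | step 14 | (1R,7S,8R,10S)-8-hydroxy-3-oxoguai-4-en-11-yl acetate | O[C@@H]1C[C@H](C)[C@H]2CC(=O)C(C)=C2C[C@@H]1C(C)(C)OC(C)=O
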